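**Plan**
1. Retrosynthesis: the epoxide goes back to the C15=C16 enol lactone; ring A is cut at C4–C5 (key cut, leaving a C5 ketone and a 4-methylpent-4-enyl chain on C10); ring C is cut at the spiro bond C13–C14; the butenolide at C15=C16 (metathesis); then C10–C1 and C9–C11 (one three-component coupling) and C8–C14 (enolate alkylation). Ring B is the ring of (S)-carvone.
2. Forward order: ring B (carvone alkylation, Wharton transposition, Criegee rearrangement) → C9 and C10 side chains in one operation → butenolide ring → ring C with the spiro centre → ring A, the last ring of the skeleton → epoxide oxygen as the closing functional-group operation.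
3. Enabling feature: the C5 ketone of ring B lies next to the quaternary C10, which carries equatorially the chain C1(OAc)–C2–C3–C4(CH3)=CH2. Hydrogen-atom transfer to the terminal CH2 puts a tertiary radical on C4, five atoms from the carbonyl carbon, so one 6-exo addition makes the hindered C4–C5 bond, the gem-dimethyl group and the C5 carbinol together.
4. Stereochemistry: C7 is the carvone stereocentre (Criegee, retention); C8 from trans alkylation; C9, C10 and C1 from anti conjugate addition and a closed aldol; C13 and C14 from the spiro-alkylation; C5 from the chair-locked ring B; the epoxide face from bromohydrin formation followed by inversion.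

Key step: step 14

Remark: locants follow the cassane skeleton of the target (C1 OAc, C4 CMe2, C5 OH, C7 OAc, C8/C9 ring-fusion CH, C10 C–CH3, C11 the CH2 of ring C, C12 lactone C=O, C13 spiro carbon, C14 CH–CO2Me, C15 the CH on C13, C16 the O–CH–O carbon; β = face of the C10 methyl group), and (S)-carvone, allyl diethylphosphonoacetate and 4-methylpent-4-en-1-ol are taken as commercial.

**Route**

Step 1
Reactants: 1 (S)-carvone
Product: 3 methyl 2-[(1,6-trans)-3-methyl-2-oxo-6-(prop-1-en-2-yl)cyclohex-3-en-1-yl]acetate, via carvone lithium dienolate 2 (not isolated)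
Conditions: LiN(iPr)2, THF, −78 °C; then BrCH2CO2Me, DMPU, −78 → −20 °C
Reagents that add atoms: methyl bromoacetate COC(=O)CBr
Why: Kinetic enolate alkylation, in which the cross-conjugated C6 dienolate of the enone takes up the α-bromo ester anti to the neighbouring isopropenyl group, so that the future C8 centre is set trans to the future C7 oxygen.

Step 2
Reactants: 3 methyl 2-[(1,6-trans)-3-methyl-2-oxo-6-(prop-1-en-2-yl)cyclohex-3-en-1-yl]acetate
Product: 4 methyl 2-[(1,6-trans)-3,4-epoxy-3-methyl-2-oxo-6-(prop-1-en-2-yl)cyclohexyl]acetate (epoxide oxygen trans to the isopropenyl group)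
Conditions: 30% H2O2, NaOH (cat.), MeOH, 0 °C
Reagents that add atoms: hydrogen peroxide OO
Why: Weitz–Scheffer nucleophilic epoxidation of the enone, with hydroperoxide adding to the β-carbon anti to the isopropenyl group (this centre is erased in step 5) under a short, cold, catalytic-base protocol that should spare the methyl ester.

Step 3
Reactants: 4 epoxy ketone
Product: 6 methyl 2-[(1,6-trans; 1,4-cis)-4-hydroxy-3-methyl-6-(prop-1-en-2-yl)cyclohex-2-en-1-yl]acetate, via epoxy hydrazone 5 (not isolated)
Conditions: N2H4·H2O, AcOH (cat.), MeOH, 0 °C → rt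
Reagents that add atoms: none
Why: Wharton transposition, in which the epoxy hydrazone fragments with loss of dinitrogen to the allylic alcohol, moving the oxygen function across the methyl-bearing carbon so that the carbinol carbon becomes C5 and the alkene becomes C9=C10.

Step 4
Reactants: 6 transposed allylic alcohol
Product: 8 methyl 2-bromo-2-[(1,6-trans; 1,4-cis)-4-hydroxy-3-methyl-6-(prop-1-en-2-yl)cyclohex-2-en-1-yl]acetate (both CHBr epimers), via dilithium alkoxide enolate 7 (not isolated)
Conditions: LiN(iPr)2 (2.2 equiv), THF, −78 °C; BrCl2C–CCl2Br, −78 °C; then H2O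
Reagents that add atoms: 1,2-dibromo-1,1,2,2-tetrachloroethane ClC(Cl)(Br)C(Cl)(Cl)Br
Why: Electrophilic α-bromination of an ester enolate, with the alcohol masked in the flask as its lithium alkoxide; the new C14 centre is left as a mixture because it is equilibrated in step 13.

Step 5
Reactants: 8 bromo ester allylic alcohol
Product: 9 methyl 2-bromo-2-[(1,6-trans)-3-methyl-4-oxo-6-(prop-1-en-2-yl)cyclohex-2-en-1-yl]acetate
Conditions: Dess–Martin periodinane, NaHCO3, CH2Cl2, 0 °C → rt
Reagents that add atoms: none
Why: Dess–Martin oxidation of the allylic alcohol gives the transposed enone (a 4-substituted carvone of the opposite series) under non-basic conditions that the α-bromo ester tolerates; no stereocentre is formed.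

Step 6
Reactants: 9 transposed enone
Product: 11 methyl 2-[(1,6-trans)-6-acetoxy-3-methyl-4-oxocyclohex-2-en-1-yl]-2-bromoacetate, via methoxy hydroperoxide 10 (not isolated)
Conditions: O3, CH2Cl2/MeOH 4:1, −78 °C; then Ac2O, Et3N, DMAP (cat.), 0 °C → rt
Reagents that add atoms: ozone [O-][O+]=O; methanol CO
Why: Ozonolysis in methanol cleaves only the electron-rich isopropenyl group, and acylation of the α-methoxy hydroperoxide triggers the Criegee rearrangement, in which the ring carbon migrates to oxygen with retention, so that the carvone stereocentre becomes the 7β-acetoxy centre (the acetyl carbons are the former isopropenyl carbons).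

Step 7
Reactants: 12 allyl diethylphosphonoacetate
Product: 14 allyl 2-(diethoxyphosphoryl)-3-(trimethylsilyl)propanoate, via sodium phosphonoacetate 13 (not isolated)
Conditions: NaH, DME, 0 °C; then ICH2SiMe3, 70 °C
Reagents that add atoms: (iodomethyl)trimethylsilane C[Si](C)(C)CI
Why: C-alkylation of the stabilised phosphonoacetate anion with the α-silyl iodide, the standard entry to 2-(silylmethyl)acrylates; no stereocentre of consequence is formed.

Step 8
Reactants: 14 silylmethyl phosphonoacetate
Product: 15 allyl 2-[(trimethylsilyl)methyl]prop-2-enoate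
Conditions: 37% aq. HCHO, K2CO3, THF/H2O, rt
Reagents that add atoms: formaldehyde C=O
Why: Horner–Wadsworth–Emmons methylenation with formaldehyde gives the ester-bearing allylsilane, which already holds C11, C13 and C12 and the allyl ester needed for the later lactone ring.

Step 9
Reactants: 16 4-methylpent-4-en-1-ol
Product: 17 4-methylpent-4-enal
Conditions: Dess–Martin periodinane, CH2Cl2, 0 °C → rt (used as a solution)
Reagents that add atoms: none
Why: Dess–Martin oxidation of a primary alcohol stops at the aldehyde and leaves the 1,1-disubstituted alkene untouched.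

Step 10
Reactants: 11 acetoxy enone; 15 allylsilane; 17 4-methylpent-4-enal
Product: 19 7β-acetoxy-8α-[bromo(methoxycarbonyl)methyl]-9β-[2-(allyloxycarbonyl)prop-2-en-1-yl]-10α-[(1S)-1-hydroxy-4-methylpent-4-en-1-yl]-10β-methylcyclohexan-5-one, via trichlorotitanium enolate 18 (not isolated)
Conditions: TiCl4, CH2Cl2, −78 °C; 15; then 17, −78 → −40 °C; aq. NaHCO3
Reagents that add atoms: none
Why: Hosomi–Sakurai conjugate allylation with aldol capture of the titanium enolate, in which the allyl unit adds to C9 anti to the adjacent branched C8 substituent (the small 7-acetoxy group should not override it), the aldehyde then adds to C10 anti to the new C9 arm, and the closed chair (Zimmerman–Traxler) transition state of the ring enolate places the C1 hydroxyl syn to the methyl group, which is the (1S) configuration needed for the 1α-acetate.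

Step 11
Reactants: 19 aldol adduct
Product: 20 C1 acetate of 19 (1S; 7β-OAc)
Conditions: Ac2O, Sc(OTf)3 (1 mol %), MeCN, −20 °C
Reagents that add atoms: acetic anhydride CC(=O)OC(C)=O
Why: Lewis acid-catalysed acetylation esterifies the hindered neopentylic alcohol without base, which avoids retro-aldol cleavage and β-elimination of the C7 acetate; no stereocentre changes.

Step 12
Reactants: 20 diacetate with acrylate allyl ester
Product: 21 butenolide (C9 now carries a (2-oxo-2,5-dihydrofuran-3-yl)methyl group)
Conditions: second-generation Grubbs catalyst RuCl2(=CHPh)(PCy3)(H2IMes) (5 mol %), CH2Cl2, 40 °C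
Reagents that add atoms: none
Why: Ring-closing metathesis of the allyl ester with the acrylate methylene closes the five-membered lactone (C12, C13, C15, C16, O) with loss of ethene, while the 1,1-disubstituted alkene of the C10 chain is too hindered to compete.

Step 13
Reactants: 21 butenolide bromo ester
Product: 23 spiro enol lactone with rings B and C closed (14β-CO2Me; C15 β and C12 α on C13; C5 ketone; ring A open), via cesium furanolate 22 (not isolated)
Conditions: Cs2CO3, Bu4NBr (cat.), MeCN, 0 °C → rt
Reagents that add atoms: none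
Why: Deconjugative α-alkylation of a butenolide dienolate, in which γ-deprotonation gives the 2-oxidofuran whose α-carbon C13 displaces the α-bromo ester 5-exo-tet (attack through C16 would need a seven-membered ring); bromide exchange interconverts the C14 bromide epimers, so the closure should funnel through the transition state with the ester β and pseudo-equatorial and with the C15–H edge of the planar furanolate, not its carbonyl, next to that ester, which sets C14 and the spiro centre C13.

Step 14
Reactants: 23 spiro enol lactone ketone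
Product: 26 methyl 1α,7β-diacetoxy-5α-hydroxy tetracyclic enol lactone (the target without the epoxide oxygen; C15=C16), via tertiary C4 radical 24 (not isolated), via C5 alkoxy radical 25 (not isolated)
Conditions: Fe(acac)3 (0.5 equiv), PhSiH3 (2.5 equiv, slow addition), iPrOH/THF 1:1, degassed, 40 °C
Reagents that add atoms: none
Why: An iron hydride formed from Fe(acac)3 and PhSiH3 transfers a hydrogen atom to the terminal CH2 of the 1,1-disubstituted alkene, the tertiary C4 radical 24 adds to the C5 carbonyl carbon, and the alkoxy radical 25 is reduced to the tertiary alcohol. The closest known reaction type is the hydrogen-atom-transfer-initiated reductive radical cyclisation of alkene-tethered ketones with Fe(acac)3 and PhSiH3. Ring A closes in the 6-exo-trig mode onto C=O, forming C4–C5 and with it the gem-dimethyl carbon and the carbinol. C5 is the only new stereocentre: ring B is held as a chair by the trans-fused ring C with the C10 chain equatorial, so equatorial attack gives the trans-decalin with the axial 5α-oxygen, whereas axial attack would force one C4 methyl group over ring B against the axial hydrogens on C7 and C9, and the reversibility of the addition lets the system settle on the trans product. The step needs hydrogen-atom transfer to the terminal alkene in preference to the C15=C16 enol lactone and reduction of 25 faster than its β-scission; the faster transfer to an alkene that gives a tertiary radical, the limited silane supply and the protic co-solvent are relied on for this.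

Step 15
Reactants: 26 tetracyclic enol lactone
Product: 27 (15,16-trans)-15-bromo-16-hydroxy lactone (bromine on the lactone face turned towards C11)
Conditions: NBS, THF/H2O 4:1, 0 °C
Reagents that add atoms: N-bromosuccinimide O=C1CCC(=O)N1Br; water O
Why: Bromohydrin formation on an enol ester, in which electrophilic bromine attacks C15 from the face away from the cis C14 ester and water opens the resulting oxocarbenium ion at C16 trans to bromine, giving the bromo lactol.

Step 16
Reactants: 27 bromo lactol
Product: 28 spirocaesalmin
Conditions: Ag2O, 4 Å MS, CH2Cl2, rt, dark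
Reagents that add atoms: none
Why: Proposed new method: 27 is a 2-bromo hemiacylal, and silver ion should assist departure of the C15 bromide while the anti lactol oxygen on C16 closes the three-membered ring with inversion at C15, so the epoxide oxygen ends on the face opposite to the bromine, that is syn to C14 as in the target, and the non-basic medium should keep the lactol from opening to the α-bromo aldehyde carboxylate; the closest known reaction type is the halohydrin-to-epoxide closure with Ag2O or base, including the closure of glycal-derived 2-halo hemiacetals to 1,2-anhydro sugars.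

**Compound list**
1 | (S)-carvone, (5S)-2-methyl-5-(prop-1-en-2-yl)cyclohex-2-en-1-one | CC1=CC[C@@H](CC1=O)C(C)=C | starting material
2 | carvone lithium dienolate (O-lithiated, enolised towards C6) | CC1=CC[C@@H](C=C1O[Li])C(C)=C | intermediate
3 | methyl 2-[(1,6-trans)-3-methyl-2-oxo-6-(prop-1-en-2-yl)cyclohex-3-en-1-yl]acetate | COC(=O)C[C@@H]1[C@@H](C(C)=C)CC=C(C)C1=O | intermediate
4 | methyl 2-[(1,6-trans)-3,4-epoxy-3-methyl-2-oxo-6-(prop-1-en-2-yl)cyclohexyl]acetate, epoxide oxygen trans to isopropenyl | COC(=O)C[C@@H]1[C@@H](C(C)=C)C[C@@H]2O[C@]2(C)C1=O | intermediate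
5 | hydrazone of 4 at the ring ketone | COC(=O)C[C@@H]1[C@@H](C(C)=C)C[C@@H]2O[C@]2(C)C1=NN | intermediate
6 | methyl 2-[(1,6-trans; 1,4-cis)-4-hydroxy-3-methyl-6-(prop-1-en-2-yl)cyclohex-2-en-1-yl]acetate | COC(=O)C[C@@H]1[C@@H](C(C)=C)C[C@H](O)C(C)=C1 | intermediate
7 | dilithium alkoxide ester enolate of 6 | COC(O[Li])=C[C@@H]1[C@@H](C(C)=C)C[C@H](O[Li])C(C)=C1 | intermediate
8 | methyl 2-bromo-2-[(1,6-trans; 1,4-cis)-4-hydroxy-3-methyl-6-(prop-1-en-2-yl)cyclohex-2-en-1-yl]acetate, both CHBr epimers | COC(=O)C(Br)[C@@H]1[C@@H](C(C)=C)C[C@H](O)C(C)=C1 | intermediate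
9 | methyl 2-bromo-2-[(1,6-trans)-3-methyl-4-oxo-6-(prop-1-en-2-yl)cyclohex-2-en-1-yl]acetate | COC(=O)C(Br)[C@@H]1[C@@H](C(C)=C)CC(=O)C(C)=C1 | intermediate
10 | methyl 2-bromo-2-[(1,6-trans)-6-(1-hydroperoxy-1-methoxyethyl)-3-methyl-4-oxocyclohex-2-en-1-yl]acetate, mixture at the peroxy carbon | COC(=O)C(Br)[C@@H]1[C@@H](C(C)(OC)OO)CC(=O)C(C)=C1 | intermediate
11 | methyl 2-[(1,6-trans)-6-acetoxy-3-methyl-4-oxocyclohex-2-en-1-yl]-2-bromoacetate (ring B: C5 ketone, C9=C10, 7β-OAc, 8α side chain) | COC(=O)C(Br)[C@@H]1[C@@H](OC(C)=O)CC(=O)C(C)=C1 | intermediate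
12 | allyl diethylphosphonoacetate | CCOP(=O)(OCC)CC(=O)OCC=C | starting material
13 | sodium salt of 12 (phosphonoacetate carbanion) | CCOP(=O)(OCC)[CH-]C(=O)OCC=C.[Na+] | intermediate
14 | allyl 2-(diethoxyphosphoryl)-3-(trimethylsilyl)propanoate | CCOP(=O)(OCC)C(C[Si](C)(C)C)C(=O)OCC=C | intermediate
15 | allyl 2-[(trimethylsilyl)methyl]prop-2-enoate | C=CCOC(=O)C(=C)C[Si](C)(C)C | intermediate
16 | 4-methylpent-4-en-1-ol | CC(=C)CCCO | starting material
17 | 4-methylpent-4-enal | CC(=C)CCC=O | intermediate
18 | trichlorotitanium enolate (C5–O–TiCl3, C5=C10) of the C9-allylated ketone | COC(=O)C(Br)[C@@H]1[C@@H](OC(C)=O)CC(O[Ti](Cl)(Cl)Cl)=C(C)[C@H]1CC(=C)C(=O)OCC=C | intermediate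
19 | 7β-acetoxy-8α-[bromo(methoxycarbonyl)methyl]-9β-[2-(allyloxycarbonyl)prop-2-en-1-yl]-10α-[(1S)-1-hydroxy-4-methylpent-4-en-1-yl]-10β-methylcyclohexan-5-one | COC(=O)C(Br)[C@@H]1[C@@H](OC(C)=O)CC(=O)[C@](C)([C@@H](O)CCC(C)=C)[C@H]1CC(=C)C(=O)OCC=C | intermediate
20 | C1 acetate of 19 | COC(=O)C(Br)[C@@H]1[C@@H](OC(C)=O)CC(=O)[C@](C)([C@@H](OC(C)=O)CCC(C)=C)[C@H]1CC(=C)C(=O)OCC=C | intermediate
21 | butenolide: as 20, but C9 carries a (2-oxo-2,5-dihydrofuran-3-yl)methyl group | COC(=O)C(Br)[C@@H]1[C@@H](OC(C)=O)CC(=O)[C@](C)([C@@H](OC(C)=O)CCC(C)=C)[C@H]1CC2=CCOC2=O | intermediate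
22 | cesium furan-2-olate of 21 | COC(=O)C(Br)[C@@H]1[C@@H](OC(C)=O)CC(=O)[C@](C)([C@@H](OC(C)=O)CCC(C)=C)[C@H]1Cc2ccoc2[O-].[Cs+] | intermediate
23 | spiro enol lactone: trans-fused rings B and C, C5 ketone, 7β-OAc, 14β-CO2Me, spiro C13 with C12(=O) α and C15 β, C15=C16, C10 with β-methyl and α-[(1S)-1-acetoxy-4-methylpent-4-enyl] | COC(=O)[C@H]1[C@@H]2[C@@H](OC(C)=O)CC(=O)[C@](C)([C@@H](OC(C)=O)CCC(C)=C)[C@H]2C[C@]13C(=O)OC=C3 | intermediate
24 | tertiary C4 radical from 23 | COC(=O)[C@H]1[C@@H]2[C@@H](OC(C)=O)CC(=O)[C@](C)([C@@H](OC(C)=O)CC[C](C)C)[C@H]2C[C@]13C(=O)OC=C3 | intermediate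
25 | C5 alkoxy radical of the tetracycle | COC(=O)[C@H]1[C@@H]2[C@@H](OC(C)=O)C[C@@]3([O])C(C)(C)CC[C@H](OC(C)=O)[C@]3(C)[C@H]2C[C@]12C(=O)OC=C2 | intermediate
26 | tetracyclic enol lactone: 1α,7β-diacetoxy, 5α-hydroxy, 14β-CO2Me, C15=C16 | COC(=O)[C@H]1[C@@H]2[C@@H](OC(C)=O)C[C@@]3(O)C(C)(C)CC[C@H](OC(C)=O)[C@]3(C)[C@H]2C[C@]12C(=O)OC=C2 | intermediate
27 | (15,16-trans)-15-bromo-16-hydroxy lactone, bromine on the face towards C11 | COC(=O)[C@H]1[C@@H]2[C@@H](OC(C)=O)C[C@@]3(O)C(C)(C)CC[C@H](OC(C)=O)[C@]3(C)[C@H]2C[C@]12C(=O)O[C@H](O)[C@H]2Br | intermediate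
28 | spirocaesalmin | COC(=O)[C@H]1[C@@H]2[C@@H](OC(C)=O)C[C@@]3(O)C(C)(C)CC[C@H](OC(C)=O)[C@]3(C)[C@H]2C[C@]12C(=O)O[C@@H]1O[C@@H]12 | target

**Step count and risks**
Total steps: 16. Longest linear sequence: 13 (steps 1–6 and 10–16).

Steps most likely to fail:

1. Step 16 (proposed new method). What may go wrong: the lactol opens to the α-bromo aldehyde carboxylate, C15 epimerises or the acyloxy group migrates, so the epoxide fails to close or closes on both faces. Fallback: setting out from 26, the enol lactone is epoxidised directly under reagent control by a Shi epoxidation, a reaction known for enol esters. The enantiomer of the carbohydrate-derived ketone that delivers oxygen to the face syn to C14 is used with Oxone (2KHSO5·KHSO4·K2SO4) at buffered pH 8 in MeCN/H2O at 0 °C. This returns to the route at 28 and makes no new compound (F0).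

2. Step 14. What may go wrong: hydrogen-atom transfer to the enol lactone double bond competes, the alkoxy radical fragments, or facial control at C5 is insufficient. Fallback (ring A by carbonyl allylation and ring-closing metathesis): setting out from 11, the allylation–aldol of step 10 is run with acrolein in place of 17 to give the C1 vinyl carbinol F1. Acetylation as in step 11 gives the diacetate F2. Metathesis as in step 12 gives the butenolide F3, the neopentylic C1 vinyl group being the slowest alkene present. Spiro-alkylation as in step 13 gives the ring C spiro lactone F4. Barbier addition of prenyl bromide with indium metal (In, DMF/H2O) to the C5 ketone, through the γ-carbon of the allylindium and from the equatorial direction, gives the C5 carbinol F5, which already holds C4 with both methyl groups. RuCl2(=CH-o-iPrOC6H4)(H2IMes) then joins the C1 and C4 vinyl groups to the ring A cyclohexene F6 (C2=C3). Hydroxyl-directed hydrogenation with [Ir(cod)(PCy3)(py)]PF6 and H2 saturates C2=C3 and returns to the route at 26.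

3. Step 10. What may go wrong: the ester-deactivated allylsilane reacts too slowly, the facial selectivity at C9 is poor because the C7 and C8 substituents direct to opposite faces, or the hindered titanium enolate fails to add to the aldehyde. Fallback (two separate, open-chain events): setting out from 11, conjugate allylation with 15 catalysed by Me3SiNTf2 (CH2Cl2, −78 °C) stops at the trimethylsilyl enol ether F7, which is isolated. A separate Mukaiyama aldol addition with 17 (BF3·OEt2, CH2Cl2, −78 °C) then returns to the route at 19.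

**Further compounds**
F0 | step 16 | none | none
F1 | step 14 | C1 vinyl carbinol (aldol adduct of 18 with acrolein) | COC(=O)C(Br)[C@@H]1[C@@H](OC(C)=O)CC(=O)[C@](C)([C@@H](O)C=C)[C@H]1CC(=C)C(=O)OCC=C
F2 | step 14 | C1 acetate of F1 | COC(=O)C(Br)[C@@H]1[C@@H](OC(C)=O)CC(=O)[C@](C)([C@@H](OC(C)=O)C=C)[C@H]1CC(=C)C(=O)OCC=C
F3 | step 14 | butenolide from F2 | COC(=O)C(Br)[C@@H]1[C@@H](OC(C)=O)CC(=O)[C@](C)([C@@H](OC(C)=O)C=C)[C@H]1CC2=CCOC2=O
F4 | step 14 | spiro enol lactone with a 1-acetoxyprop-2-enyl chain on C10 | COC(=O)[C@H]1[C@@H]2[C@@H](OC(C)=O)CC(=O)[C@](C)([C@@H](OC(C)=O)C=C)[C@H]2C[C@]13C(=O)OC=C3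
F5 | step 14 | C5 carbinol bearing the 2-methylbut-3-en-2-yl group (5α-OH) | COC(=O)[C@H]1[C@@H]2[C@@H](OC(C)=O)C[C@@](O)(C(C)(C)C=C)[C@](C)([C@@H](OC(C)=O)C=C)[C@H]2C[C@]13C(=O)OC=C3
F6 | step 14 | 2,3-didehydro analogue of 26 | COC(=O)[C@H]1[C@@H]2[C@@H](OC(C)=O)C[C@@]3(O)C(C)(C)C=C[C@H](OC(C)=O)[C@]3(C)[C@H]2C[C@]12C(=O)OC=C2
F7 | step 10 | trimethylsilyl enol ether (C5–O–SiMe3, C5=C10) of the C9-allylated ketone | COC(=O)C(Br)[C@@H]1[C@@H](OC(C)=O)CC(O[Si](C)(C)C)=C(C)[C@H]1CC(=C)C(=O)OCC=C
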